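## Retrosynthetic overview

1. The enal is unveiled last from a tert-butyl cinnamate (ester reduction, then MnO2 oxidation); the phenol stays silylated until the final step.
2. The 1,4-dioxane ring is the only ring made (both benzene rings are bought). It is closed by Pd-catalysed intramolecular C–O coupling of a benzylic alcohol onto an ortho-bromide, with retention, so a syn-1,2-dioxygenated chain gives the trans ring.
3. Key C–C disconnection is the bond between the two stereocentres: an Evans syn aldol of an (R)-oxazolidinone aryloxyacetimide with TIPS-protected syringaldehyde sets both centres at once.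
4. The imide comes from 3-bromo-4-hydroxybenzaldehyde (Williamson ether, Wittig, selective hydrolysis, N-acylation); the aldehyde comes from syringaldehyde.
5. Order: aldol, auxiliary reduction, primary-OH tritylation, dioxane ring closure, side-chain adjustment, desilylation.

Assumption: the SMILES is read as the (2S,3S)-trans-2,3-dihydro-1,4-benzodioxine, with the aryl group at C3, CH2OH at C2 and the (E)-propenal at C6.

## Route

Step 1
Reactants: 1 3-bromo-4-hydroxybenzaldehyde; 2 methyl bromoacetate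
Product: 3 methyl 2-(2-bromo-4-formylphenoxy)acetate
Conditions: K2CO3, DMF, rt
Reagents that add atoms: none
Why: Williamson ether synthesis; the phenoxide displaces bromide from the activated α-bromo ester by SN2 and no stereocentre is involved.

Step 2
Reactants: 3 methyl 2-(2-bromo-4-formylphenoxy)acetate; 4 tert-butyl (triphenylphosphoranylidene)acetate
Product: 5 tert-butyl (E)-3-[3-bromo-4-(2-methoxy-2-oxoethoxy)phenyl]prop-2-enoate
Conditions: toluene, 80 °C
Reagents that add atoms: none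
Why: Wittig olefination with a stabilised ylide under neutral conditions gives the E-cinnamate selectively and leaves the methyl ester untouched.

Step 3
Reactants: 5 tert-butyl (E)-3-[3-bromo-4-(2-methoxy-2-oxoethoxy)phenyl]prop-2-enoate
Product: 6 2-{2-bromo-4-[(E)-3-tert-butoxy-3-oxoprop-1-en-1-yl]phenoxy}acetic acid
Conditions: LiOH·H2O (1.1 equiv), THF/H2O, 0 °C; then 1 M HCl
Reagents that add atoms: lithium hydroxide, [Li+].[OH-]
Why: Chemoselective saponification; the unhindered α-aryloxy methyl ester hydrolyses within minutes, while the hindered conjugated tert-butyl ester is inert at 0 °C.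

Step 4
Reactants: 6 2-{2-bromo-4-[(E)-3-tert-butoxy-3-oxoprop-1-en-1-yl]phenoxy}acetic acid; 7 (R)-4-benzyloxazolidin-2-one
Product: 9 (R)-4-benzyl-3-(2-{2-bromo-4-[(E)-3-tert-butoxy-3-oxoprop-1-en-1-yl]phenoxy}acetyl)oxazolidin-2-one, via mixed pivalic anhydride 8 (not isolated)
Conditions: PivCl, Et3N, THF, −20 °C; then 7, LiCl, −20 °C → rt
Reagents that add atoms: none
Why: N-acylation of the oxazolidinone through a mixed anhydride; the auxiliary attacks the less hindered aryloxyacetyl carbonyl, not the pivaloyl one.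

Step 5
Reactants: 10 syringaldehyde (4-hydroxy-3,5-dimethoxybenzaldehyde)
Product: 11 3,5-dimethoxy-4-[(triisopropylsilyl)oxy]benzaldehyde
Conditions: TIPSCl, imidazole, DMF, rt
Reagents that add atoms: chlorotriisopropylsilane, CC(C)[Si](Cl)(C(C)C)C(C)C
Why: Phenol silylation; the bulky TIPS ether, flanked by two methoxy groups, is robust to boron Lewis acid, hydride, carbonate base and mild acid, and is cleaved by fluoride at the end.

Step 6
Reactants: 9 (R)-4-benzyl-3-(2-{2-bromo-4-[(E)-3-tert-butoxy-3-oxoprop-1-en-1-yl]phenoxy}acetyl)oxazolidin-2-one; 11 3,5-dimethoxy-4-[(triisopropylsilyl)oxy]benzaldehyde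
Product: 14 (R)-4-benzyl-3-[(2R,3S)-2-{2-bromo-4-[(E)-3-tert-butoxy-3-oxoprop-1-en-1-yl]phenoxy}-3-{3,5-dimethoxy-4-[(triisopropylsilyl)oxy]phenyl}-3-hydroxypropanoyl]oxazolidin-2-one, via dibutylboron Z-enolate 12 (not isolated), via dibutylboron aldolate 13 (not isolated)
Conditions: Bu2BOTf, i-Pr2NEt, CH2Cl2, −78 → 0 °C; then 11, −78 → 0 °C; then pH 7 buffer, MeOH, 30% H2O2, 0 °C
Reagents that add atoms: none
Why: Evans syn aldol; the Z-boron enolate reacts through a closed Zimmerman–Traxler chair in which the benzyl group of the (R)-auxiliary shields one enolate face, setting C2 (R, aryloxy-bearing) and C3 (S, carbinol) together as the syn pair.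

Step 7
Reactants: 14 the syn-aldol imide
Product: 15 tert-butyl (E)-3-{3-bromo-4-[((1S,2S)-1-{3,5-dimethoxy-4-[(triisopropylsilyl)oxy]phenyl}-1,3-dihydroxypropan-2-yl)oxy]phenyl}prop-2-enoate
Conditions: LiBH4, THF, 0 °C; aq. NH4Cl
Reagents that add atoms: none
Why: Reductive cleavage of the N-acyl oxazolidinone; hydride attacks the activated exocyclic imide carbonyl, the tert-butyl enoate is inert at 0 °C, and neither stereocentre is touched (the C2 descriptor changes from R to S only through CIP priorities).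

Step 8
Reactants: 15 the (1S,2S)-diol
Product: 16 tert-butyl (E)-3-{3-bromo-4-[((1S,2S)-1-{3,5-dimethoxy-4-[(triisopropylsilyl)oxy]phenyl}-1-hydroxy-3-(trityloxy)propan-2-yl)oxy]phenyl}prop-2-enoate
Conditions: TrCl, Et3N, DMAP (cat.), CH2Cl2, rt
Reagents that add atoms: trityl chloride, ClC(c1ccccc1)(c1ccccc1)c1ccccc1
Why: Selective tritylation of the primary hydroxyl on steric grounds; unlike a silyl group, trityl cannot migrate to the neighbouring alkoxide, so only the benzylic OH can cyclise in the next step.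

Step 9
Reactants: 16 the trityl ether bromo alcohol
Product: 17 tert-butyl (E)-3-[(2S,3S)-3-{3,5-dimethoxy-4-[(triisopropylsilyl)oxy]phenyl}-2-[(trityloxy)methyl]-2,3-dihydro-1,4-benzodioxin-6-yl]prop-2-enoate
Conditions: Pd(OAc)2 (5 mol %), rac-2-(di-tert-butylphosphino)-1,1'-binaphthyl (6 mol %), Cs2CO3, toluene, 80 °C
Reagents that add atoms: none
Why: Buchwald-type palladium-catalysed intramolecular C–O coupling closes the 1,4-dioxane ring on the ortho-bromide without breaking either C–O bond at the stereocentres, so the (1S,2S)-syn chain becomes the (2S,3S)-trans ring with retention.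

Step 10
Reactants: 17 the trityl-protected benzodioxane
Product: 18 tert-butyl (E)-3-[(2S,3S)-3-{3,5-dimethoxy-4-[(triisopropylsilyl)oxy]phenyl}-2-(hydroxymethyl)-2,3-dihydro-1,4-benzodioxin-6-yl]prop-2-enoate
Conditions: TsOH·H2O (cat.), MeOH/CH2Cl2, 0 °C → rt
Reagents that add atoms: none
Why: Acid-catalysed SN1 methanolysis of the trityl ether; the tert-butyl ester, the aryl TIPS ether and the weakly activated benzylic ring ether survive catalytic acid at room temperature.

Step 11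
Reactants: 18 the tert-butyl cinnamate alcohol
Product: 19 (E)-3-[(2S,3S)-3-{3,5-dimethoxy-4-[(triisopropylsilyl)oxy]phenyl}-2-(hydroxymethyl)-2,3-dihydro-1,4-benzodioxin-6-yl]prop-2-en-1-ol
Conditions: i-Bu2AlH (4 equiv), CH2Cl2, −78 → −20 °C; aq. potassium sodium tartrate
Reagents that add atoms: none
Why: 1,2-Reduction of the conjugated ester by the aluminium hydride gives the cinnamyl alcohol with the E-alkene intact.

Step 12
Reactants: 19 the cinnamyl alcohol diol
Product: 20 (E)-3-[(2S,3S)-3-{3,5-dimethoxy-4-[(triisopropylsilyl)oxy]phenyl}-2-(hydroxymethyl)-2,3-dihydro-1,4-benzodioxin-6-yl]prop-2-enal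
Conditions: MnO2 (activated, excess), CH2Cl2, rt
Reagents that add atoms: none
Why: MnO2 allylic oxidation is chemoselective for the cinnamyl alcohol; the saturated primary CH2OH is not oxidised and the phenol is still masked.

Step 13
Reactants: 20 the TIPS-protected enal
Product: 21 (E)-3-[(2S,3S)-3-(4-hydroxy-3,5-dimethoxyphenyl)-2-(hydroxymethyl)-2,3-dihydro-1,4-benzodioxin-6-yl]prop-2-enal (CNP0211211.1)
Conditions: Bu4NF, AcOH (1:1), THF, 0 °C
Reagents that add atoms: none
Why: Fluoride-mediated desilylation of the aryl silyl ether; the acetic acid buffer keeps the phenoxide concentration low, so the enal and the p-hydroxybenzyl aryl ether are not exposed to base.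

## Compound list

1 | 3-bromo-4-hydroxybenzaldehyde | O=Cc1ccc(O)c(Br)c1 | starting material
2 | methyl bromoacetate | COC(=O)CBr | starting material
3 | methyl 2-(2-bromo-4-formylphenoxy)acetate | COC(=O)COc1ccc(C=O)cc1Br | intermediate
4 | tert-butyl (triphenylphosphoranylidene)acetate | CC(C)(C)OC(=O)C=P(c1ccccc1)(c1ccccc1)c1ccccc1 | starting material
5 | tert-butyl (E)-3-[3-bromo-4-(2-methoxy-2-oxoethoxy)phenyl]prop-2-enoate | COC(=O)COc1ccc(/C=C/C(=O)OC(C)(C)C)cc1Br | intermediate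
6 | 2-{2-bromo-4-[(E)-3-tert-butoxy-3-oxoprop-1-en-1-yl]phenoxy}acetic acid | OC(=O)COc1ccc(/C=C/C(=O)OC(C)(C)C)cc1Br | intermediate
7 | (R)-4-benzyloxazolidin-2-one | O=C1OC[C@@H](Cc2ccccc2)N1 | starting material
8 | mixed pivalic anhydride of acid 6 | CC(C)(C)C(=O)OC(=O)COc1ccc(/C=C/C(=O)OC(C)(C)C)cc1Br | intermediate
9 | (R)-4-benzyl-3-(2-{2-bromo-4-[(E)-3-tert-butoxy-3-oxoprop-1-en-1-yl]phenoxy}acetyl)oxazolidin-2-one | O=C1OC[C@@H](Cc2ccccc2)N1C(=O)COc1ccc(/C=C/C(=O)OC(C)(C)C)cc1Br | intermediate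
10 | syringaldehyde (4-hydroxy-3,5-dimethoxybenzaldehyde) | COc1cc(C=O)cc(OC)c1O | starting material
11 | 3,5-dimethoxy-4-[(triisopropylsilyl)oxy]benzaldehyde | COc1cc(C=O)cc(OC)c1O[Si](C(C)C)(C(C)C)C(C)C | intermediate
12 | dibutylboron Z-enolate of imide 9 | O=C1OC[C@@H](Cc2ccccc2)N1/C(OB(CCCC)CCCC)=C/Oc1ccc(/C=C/C(=O)OC(C)(C)C)cc1Br | intermediate
13 | dibutylboron aldolate of 14 | O=C1OC[C@@H](Cc2ccccc2)N1C(=O)[C@H](Oc1ccc(/C=C/C(=O)OC(C)(C)C)cc1Br)[C@@H](OB(CCCC)CCCC)c1cc(OC)c(O[Si](C(C)C)(C(C)C)C(C)C)c(OC)c1 | intermediate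
14 | (R)-4-benzyl-3-[(2R,3S)-2-{2-bromo-4-[(E)-3-tert-butoxy-3-oxoprop-1-en-1-yl]phenoxy}-3-{3,5-dimethoxy-4-[(triisopropylsilyl)oxy]phenyl}-3-hydroxypropanoyl]oxazolidin-2-one | O=C1OC[C@@H](Cc2ccccc2)N1C(=O)[C@H](Oc1ccc(/C=C/C(=O)OC(C)(C)C)cc1Br)[C@@H](O)c1cc(OC)c(O[Si](C(C)C)(C(C)C)C(C)C)c(OC)c1 | intermediate
15 | tert-butyl (E)-3-{3-bromo-4-[((1S,2S)-1-{3,5-dimethoxy-4-[(triisopropylsilyl)oxy]phenyl}-1,3-dihydroxypropan-2-yl)oxy]phenyl}prop-2-enoate | OC[C@H](Oc1ccc(/C=C/C(=O)OC(C)(C)C)cc1Br)[C@@H](O)c1cc(OC)c(O[Si](C(C)C)(C(C)C)C(C)C)c(OC)c1 | intermediate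
16 | tert-butyl (E)-3-{3-bromo-4-[((1S,2S)-1-{3,5-dimethoxy-4-[(triisopropylsilyl)oxy]phenyl}-1-hydroxy-3-(trityloxy)propan-2-yl)oxy]phenyl}prop-2-enoate | C(c1ccccc1)(c1ccccc1)(c1ccccc1)OC[C@H](Oc1ccc(/C=C/C(=O)OC(C)(C)C)cc1Br)[C@@H](O)c1cc(OC)c(O[Si](C(C)C)(C(C)C)C(C)C)c(OC)c1 | intermediate
17 | tert-butyl (E)-3-[(2S,3S)-3-{3,5-dimethoxy-4-[(triisopropylsilyl)oxy]phenyl}-2-[(trityloxy)methyl]-2,3-dihydro-1,4-benzodioxin-6-yl]prop-2-enoate | COc1cc([C@@H]2Oc3cc(/C=C/C(=O)OC(C)(C)C)ccc3O[C@H]2COC(c2ccccc2)(c2ccccc2)c2ccccc2)cc(OC)c1O[Si](C(C)C)(C(C)C)C(C)C | intermediate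
18 | tert-butyl (E)-3-[(2S,3S)-3-{3,5-dimethoxy-4-[(triisopropylsilyl)oxy]phenyl}-2-(hydroxymethyl)-2,3-dihydro-1,4-benzodioxin-6-yl]prop-2-enoate | COc1cc([C@@H]2Oc3cc(/C=C/C(=O)OC(C)(C)C)ccc3O[C@H]2CO)cc(OC)c1O[Si](C(C)C)(C(C)C)C(C)C | intermediate
19 | (E)-3-[(2S,3S)-3-{3,5-dimethoxy-4-[(triisopropylsilyl)oxy]phenyl}-2-(hydroxymethyl)-2,3-dihydro-1,4-benzodioxin-6-yl]prop-2-en-1-ol | COc1cc([C@@H]2Oc3cc(/C=C/CO)ccc3O[C@H]2CO)cc(OC)c1O[Si](C(C)C)(C(C)C)C(C)C | intermediate
20 | (E)-3-[(2S,3S)-3-{3,5-dimethoxy-4-[(triisopropylsilyl)oxy]phenyl}-2-(hydroxymethyl)-2,3-dihydro-1,4-benzodioxin-6-yl]prop-2-enal | COc1cc([C@@H]2Oc3cc(/C=C/C=O)ccc3O[C@H]2CO)cc(OC)c1O[Si](C(C)C)(C(C)C)C(C)C | intermediate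
21 | (E)-3-[(2S,3S)-3-(4-hydroxy-3,5-dimethoxyphenyl)-2-(hydroxymethyl)-2,3-dihydro-1,4-benzodioxin-6-yl]prop-2-enal (CNP0211211.1) | COc1cc([C@@H]2Oc3cc(/C=C/C=O)ccc3O[C@H]2CO)cc(OC)c1O | target

## Step count and risk

Total step count: 13. Longest linear sequence: 12 (steps 1–4 and 6–13; step 5 is the one-step side branch).

**Step 6 (aldol).** The aldehyde is electron-rich and the α-aryloxy boron enolate is less nucleophilic than a propionate, so conversion or diastereoselectivity may fall short. The fallback sets out from acid 6 and comes back to the route at diol 15. Acid 6 is coupled with (R)-4-benzylthiazolidine-2-thione (EDC·HCl, DMAP, CH2Cl2) to give (R)-4-benzyl-3-(2-{2-bromo-4-[(E)-3-tert-butoxy-3-oxoprop-1-en-1-yl]phenoxy}acetyl)thiazolidine-2-thione F1. Its chlorotitanium enolate (TiCl4, i-Pr2NEt, N-methyl-2-pyrrolidinone, CH2Cl2, −78 °C) is combined with aldehyde 11 to give the Evans-syn (2R,3S) thiazolidinethione aldol adduct F2 through a more Lewis-acidic, more reactive enolate. NaBH4 in THF/EtOH then cleaves the thioimide reductively to diol 15.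

**Step 9 (ring closure).** The palladium alkoxide of a hindered benzylic secondary alcohol can undergo β-hydride elimination (ketone plus hydrodebromination) instead of C–O reductive elimination. The fallback sets out from diol 15 and comes back at alcohol 18, bypassing steps 8–10. Miyaura borylation of 15 (B2pin2, PdCl2(dppf), KOAc, dioxane, 85 °C) gives tert-butyl (E)-3-{4-[((1S,2S)-1-{3,5-dimethoxy-4-[(triisopropylsilyl)oxy]phenyl}-1,3-dihydroxypropan-2-yl)oxy]-3-(4,4,5,5-tetramethyl-1,3,2-dioxaborolan-2-yl)phenyl}prop-2-enoate F3. Oxidation with NaBO3·4H2O in THF/H2O gives tert-butyl (E)-3-{4-[((1S,2S)-1-{3,5-dimethoxy-4-[(triisopropylsilyl)oxy]phenyl}-1,3-dihydroxypropan-2-yl)oxy]-3-hydroxyphenyl}prop-2-enoate F4. Catalytic TsOH·H2O in CH2Cl2 at rt then closes the ring by SN1 attack of the new phenol on the benzylic cation. The C2 centre from the aldol is untouched; the C3 centre is set under thermodynamic control in favour of the trans ring, and the minor cis isomer is removed by chromatography, giving 18.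

**Step 13 (final desilylation).** The product carries an enal and a p-hydroxybenzyl aryl ether, which under basic fluoride can open through a quinone methide and partly epimerise at C3. The fallback sets out from diol 19 and comes back at target 21, with the two last operations in reverse order. Compound 19 is desilylated first (Bu4NF, AcOH, THF, 0 °C), while no enal is present, to give (E)-3-[(2S,3S)-3-(4-hydroxy-3,5-dimethoxyphenyl)-2-(hydroxymethyl)-2,3-dihydro-1,4-benzodioxin-6-yl]prop-2-en-1-ol F5. Activated MnO2 in CH2Cl2/acetone at rt then oxidises the cinnamyl alcohol chemoselectively, in the way free-phenol cinnamyl alcohols are oxidised to their aldehydes, and gives 21 under neutral conditions.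

Further compounds

F1 | step 6 | (R)-4-benzyl-3-(2-{2-bromo-4-[(E)-3-tert-butoxy-3-oxoprop-1-en-1-yl]phenoxy}acetyl)thiazolidine-2-thione | S=C1SC[C@@H](Cc2ccccc2)N1C(=O)COc1ccc(/C=C/C(=O)OC(C)(C)C)cc1Br
F2 | step 6 | (R)-4-benzyl-3-[(2R,3S)-2-{2-bromo-4-[(E)-3-tert-butoxy-3-oxoprop-1-en-1-yl]phenoxy}-3-{3,5-dimethoxy-4-[(triisopropylsilyl)oxy]phenyl}-3-hydroxypropanoyl]thiazolidine-2-thione | S=C1SC[C@@H](Cc2ccccc2)N1C(=O)[C@H](Oc1ccc(/C=C/C(=O)OC(C)(C)C)cc1Br)[C@@H](O)c1cc(OC)c(O[Si](C(C)C)(C(C)C)C(C)C)c(OC)c1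
F3 | step 9 | tert-butyl (E)-3-{4-[((1S,2S)-1-{3,5-dimethoxy-4-[(triisopropylsilyl)oxy]phenyl}-1,3-dihydroxypropan-2-yl)oxy]-3-(4,4,5,5-tetramethyl-1,3,2-dioxaborolan-2-yl)phenyl}prop-2-enoate | OC[C@H](Oc1ccc(/C=C/C(=O)OC(C)(C)C)cc1B2OC(C)(C)C(C)(C)O2)[C@@H](O)c1cc(OC)c(O[Si](C(C)C)(C(C)C)C(C)C)c(OC)c1
F4 | step 9 | tert-butyl (E)-3-{4-[((1S,2S)-1-{3,5-dimethoxy-4-[(triisopropylsilyl)oxy]phenyl}-1,3-dihydroxypropan-2-yl)oxy]-3-hydroxyphenyl}prop-2-enoate | OC[C@H](Oc1ccc(/C=C/C(=O)OC(C)(C)C)cc1O)[C@@H](O)c1cc(OC)c(O[Si](C(C)C)(C(C)C)C(C)C)c(OC)c1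
F5 | step 13 | (E)-3-[(2S,3S)-3-(4-hydroxy-3,5-dimethoxyphenyl)-2-(hydroxymethyl)-2,3-dihydro-1,4-benzodioxin-6-yl]prop-2-en-1-ol | COc1cc([C@@H]2Oc3cc(/C=C/CO)ccc3O[C@H]2CO)cc(OC)c1O
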